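**Retrosynthetic overview**

1. Locants follow eunicellane numbering: C1/C10 ring fusion, C2–O–C9 bridge, C3 quaternary, C4 ester carbon, C11=C12–C13=O, oxepane C14–C15–C16–O–C3–C2–C1. Butanoate ⇒ C4 alcohol; oxonene ⇒ ring-closing metathesis at C6=C7; C4–C5 ⇒ chelation-controlled allylation of a C4 aldehyde; C8–C9 ⇒ methallylation of a C9 lactol.
2. C11=C12 enone ⇒ saturated C13 ketone; C15 methyl ⇒ hydroxyl-directed hydrogenation of a C15 exocyclic methylene.
3. Key disconnection C14–C15 (closes the oxepane): 7-exo-dig attack of a C13=C14 enol silane on a propargyl ether held on the C3 oxygen. The enol silane is made in the same flask by an ester-tethered Diels–Alder reaction of a 2-silyloxydiene (C12=C13–C14=C1) with a crotonate (C10=C11) on the C2 oxygen, which also closes the cyclohexane and the lactone that becomes the tetrahydrofuran.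
4. Enabling feature: in the six-membered ring the C13 carbonyl is flanked by C14, so C13=O is the retron of a 2-silyloxydiene cycloaddition that leaves its enol double bond exactly at C13=C14. C14 is joined to C15 through C1–C2–C3–O–C16, a chain that a propargyl group on the C3 oxygen completes to the seven-membered ring, with C15 as the internal alkyne carbon.
5. Acyclic precursor: C2/C3 diad from Sharpless epoxidation of a Z-allylic alcohol and invertive opening at C3 by propargyl alcohol. Ring order: cyclohexane + lactone, then oxepane (same operation), tetrahydrofuran side chain, oxonene.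

Key step: step 10

Remark: the same eunicellane locants are used for the atoms of acyclic precursors that become these positions; TBDPS = tert-butyldiphenylsilyl, TBS = tert-butyldimethylsilyl.

**Route**

Step 1
Reactants: 1 prop-2-yn-1-ol
Product: 2 tert-butyldiphenyl(prop-2-yn-1-yloxy)silane
Conditions: TBDPSCl, imidazole, DMF, 0 → 23 °C
Reagents that add atoms: tert-butylchlorodiphenylsilane, CC(C)(C)[Si](Cl)(c1ccccc1)c1ccccc1
Why: Imidazole-promoted silyl ether formation masks the future C4 hydroxyl with a group that survives the later Lewis acids and hydrides; no stereocenter is formed.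

Step 2
Reactants: 2 tert-butyldiphenyl(prop-2-yn-1-yloxy)silane
Product: 3 ethyl 4-[(tert-butyldiphenylsilyl)oxy]but-2-ynoate
Conditions: n-BuLi, THF, −78 °C; then ClCO2Et, −78 → 0 °C
Reagents that add atoms: ethyl chloroformate, CCOC(=O)Cl
Why: C-Acylation of the lithium acetylide with the chloroformate gives the ynoate that carries C1–C4; no stereocenter is formed.

Step 3
Reactants: 3 ethyl 4-[(tert-butyldiphenylsilyl)oxy]but-2-ynoate
Product: 4 ethyl (2Z)-4-[(tert-butyldiphenylsilyl)oxy]-3-methylbut-2-enoate
Conditions: MeLi (2.4 equiv), CuI (1.2 equiv), THF, 0 °C; then 3, −78 °C; MeOH at −78 °C, then aq. NH4Cl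
Reagents that add atoms: lithium dimethylcuprate (made in the flask from MeLi and CuI), [Li+].C[Cu-]C
Why: syn-Carbocupration of the ynoate (conjugate addition of a Gilman cuprate), with protonation at −78 °C before the alkenylcopper can isomerize, puts methyl and hydrogen cis and so fixes the Z olefin (C1 and C4 cis).

Step 4
Reactants: 4 ethyl (2Z)-4-[(tert-butyldiphenylsilyl)oxy]-3-methylbut-2-enoate
Product: 5 (2Z)-4-[(tert-butyldiphenylsilyl)oxy]-3-methylbut-2-en-1-ol
Conditions: iBu2AlH (2.5 equiv), CH2Cl2, −78 → 0 °C
Reagents that add atoms: none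
Why: Ester reduction by iBu2AlH is a 1,2-reduction that leaves the olefin geometry and the silyl ether untouched.

Step 5
Reactants: 5 (2Z)-4-[(tert-butyldiphenylsilyl)oxy]-3-methylbut-2-en-1-ol
Product: 6 [(2S,3R)-3-{[(tert-butyldiphenylsilyl)oxy]methyl}-3-methyloxiran-2-yl]methanol
Conditions: Ti(OiPr)4 (10 mol%), L-(+)-diethyl tartrate (12 mol%), tBuOOH, 4 Å MS, CH2Cl2, −20 °C
Reagents that add atoms: tert-butyl hydroperoxide, CC(C)(C)OO
Why: Sharpless asymmetric epoxidation with the L-(+)-tartrate catalyst should deliver oxygen to the face that gives the (2S,3R)-epoxide (the sense known for Z-3-methylalk-2-en-1-ols), which sets the C2 oxygen center and places C3 in the configuration that the later inversion corrects.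

Step 6
Reactants: 6 [(2S,3R)-3-{[(tert-butyldiphenylsilyl)oxy]methyl}-3-methyloxiran-2-yl]methanol; 7 1-(triphenyl-λ5-phosphanylidene)propan-2-one
Product: 9 (3E)-4-[(2S,3R)-3-{[(tert-butyldiphenylsilyl)oxy]methyl}-3-methyloxiran-2-yl]but-3-en-2-one, via epoxy aldehyde 8 (not isolated)
Conditions: Dess–Martin periodinane, pyridine, CH2Cl2, 0 → 23 °C; then 7, 23 °C
Reagents that add atoms: none
Why: Dess–Martin oxidation followed in the same flask by Wittig olefination with the stabilized ylide should give the E-enone (C1=C14 with C13 and C12) without isolating the sensitive epoxy aldehyde; the epoxide centers are untouched.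

Step 7
Reactants: 9 (3E)-4-[(2S,3R)-3-{[(tert-butyldiphenylsilyl)oxy]methyl}-3-methyloxiran-2-yl]but-3-en-2-one; 1 prop-2-yn-1-ol
Product: 10 (3E,5S,6S)-7-[(tert-butyldiphenylsilyl)oxy]-5-hydroxy-6-methyl-6-(prop-2-yn-1-yloxy)hept-3-en-2-one
Conditions: BF3·OEt2 (0.2 equiv), prop-2-yn-1-ol (10 equiv), CH2Cl2, −40 → 0 °C
Reagents that add atoms: none
Why: In this Lewis-acid-catalysed epoxide alcoholysis the alcohol should attack the tertiary carbon C3 with inversion (the allylic C2–O bond is deactivated by the conjugated ketone), which sets the tertiary propargyl ether center and frees the C2 hydroxyl with retention.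

Step 8
Reactants: 10 (3E,5S,6S)-7-[(tert-butyldiphenylsilyl)oxy]-5-hydroxy-6-methyl-6-(prop-2-yn-1-yloxy)hept-3-en-2-one; 11 (2E)-but-2-enoic anhydride
Product: 12 (3E,5S,6S)-7-[(tert-butyldiphenylsilyl)oxy]-6-methyl-2-oxo-6-(prop-2-yn-1-yloxy)hept-3-en-5-yl (2E)-but-2-enoate
Conditions: DMAP (0.2 equiv), Et3N, CH2Cl2, 0 → 23 °C
Reagents that add atoms: none
Why: DMAP-catalysed esterification of the only free hydroxyl installs C9–C11 as the tethered dienophile; no stereocenter is touched.

Step 9
Reactants: 12 (3E,5S,6S)-7-[(tert-butyldiphenylsilyl)oxy]-6-methyl-2-oxo-6-(prop-2-yn-1-yloxy)hept-3-en-5-yl (2E)-but-2-enoate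
Product: 13 (3E,5S,6S)-2-[(tert-butyldimethylsilyl)oxy]-7-[(tert-butyldiphenylsilyl)oxy]-6-methyl-6-(prop-2-yn-1-yloxy)hepta-1,3-dien-5-yl (2E)-but-2-enoate
Conditions: TBSOTf, Et3N, CH2Cl2, −78 → 0 °C
Reagents that add atoms: tert-butyldimethylsilyl trifluoromethanesulfonate, CC(C)(C)[Si](C)(C)OS(=O)(=O)C(F)(F)F
Why: Soft enolisation of the methyl ketone (silyl enol ether formation) should give the cross-conjugated 2-silyloxy-1,3-diene without enolising the ester.

Step 10
Reactants: 13 (3E,5S,6S)-2-[(tert-butyldimethylsilyl)oxy]-7-[(tert-butyldiphenylsilyl)oxy]-6-methyl-6-(prop-2-yn-1-yloxy)hepta-1,3-dien-5-yl (2E)-but-2-enoate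
Product: 15 tricyclic keto lactone (C9 lactone; C13 ketone; oxepane with C15 exocyclic methylene; C4–OTBDPS), via Diels–Alder adduct 14 (not isolated)
Conditions: PhMe (0.01 M), BHT, 130 °C, sealed tube; cool to 23 °C; then CH2Cl2/MeOH (10:1), [(JohnPhos)Au(NCMe)]SbF6 (5 mol%), 23 → 40 °C
Reagents that add atoms: none
Why: Heating triggers an ester-tethered intramolecular Diels–Alder reaction of the 2-silyloxydiene (C12=C13–C14=C1) with the crotonate (C10=C11), the closest known type being thermal cycloadditions of dienyl esters and of 2-silyloxydienes; it forms C1–C10 and C11–C12, closes the cyclohexene by [4+2] and the γ-lactone by the fused tether mode, and leaves the enol silane double bond regiospecifically at C13=C14. Facial control comes from C2: A(1,3) strain keeps H2 in the diene plane so that the lactone oxygen delivers the dienophile anti to the C3 arm (C14 trans to C3, H1 trans to H2), the endo tether carbonyl gives the cis fusion at C1/C10, and the E-crotonate places the transient C11 methyl trans to C9. Cationic monovalent gold then activates the terminal alkyne of the propargyl ether on the C3 oxygen, and the enol silane attacks through C14 at the internal carbon C15 (7-exo-dig carbocyclisation, the silyl enol ether variant of the Conia-ene reaction, known for five- to seven-membered rings), which closes the oxepane by the C14–C15 bond, while methanol takes the silyl group and protodeaurates to leave the C13 ketone and the C15 methylene. C14 is set by the tether, because the C1–C2 bond holds the alkyne over one face of the enol silane and C15 must enter cis to C2 (H14 cis to H1). The selectivities needed are crotonate over alkyne as dienophile (matched electron-rich diene and electron-poor alkene; the unactivated alkyne should be inert at this temperature), 7-exo over 8-endo attack (Markovnikov addition to a terminal alkyne), and C–C bond formation over simple protodesilylation (intramolecular capture through a seven-membered transition state). The acyclic diene could reach the alkyne only through a nine-membered ring, so only the cycloadduct should cyclise and the substrate orders the sequence.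

Step 11
Reactants: 15 tricyclic keto lactone
Product: 16 lactol diol (C9 hemiacetal and C13 carbinol; both as epimer mixtures; C15 methylene retained)
Conditions: iBu2AlH (3.5 equiv), CH2Cl2, −78 °C
Reagents that add atoms: none
Why: Hydride reduction at −78 °C should stop the γ-lactone at the lactol and take the ketone to the C13 carbinol, which is wanted as the directing group for step 12; both new centers are erased later (steps 13 and 14), so no selectivity is needed.

Step 12
Reactants: 16 lactol diol
Product: 17 (15R)-methyl lactol diol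
Conditions: [Ir(cod)(PCy3)(py)]PF6 (10 mol%), H2 (1 atm), CH2Cl2, 23 °C
Reagents that add atoms: none
Why: In this hydroxyl-directed homogeneous hydrogenation the iridium bound to the C13 oxygen should add H2 to the face of the C15 methylene on which C13 lies, so that H15 ends cis to C13 and the new methyl trans to it (15R).

Step 13
Reactants: 17 (15R)-methyl lactol diol; 18 trimethyl(2-methylprop-2-en-1-yl)silane
Product: 19 (9S)-9-(2-methylprop-2-en-1-yl) tetrahydrofuran with free C13 carbinol (epimer mixture at C13)
Conditions: BF3·OEt2 (3 equiv), CH2Cl2, −78 → −20 °C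
Reagents that add atoms: none
Why: In this Hosomi–Sakurai C-glycosylation BF3 ionises the lactol to the bicyclic oxocarbenium ion and the allylsilane should attack C9 on the convex face, anti to the C10–C11 bond, which gives the 2,9-cis tetrahydrofuran (9S).

Step 14
Reactants: 19 (9S)-9-(2-methylprop-2-en-1-yl) tetrahydrofuran with free C13 carbinol
Product: 20 saturated C13 ketone
Conditions: Dess–Martin periodinane, pyridine, CH2Cl2, 23 °C
Reagents that add atoms: none
Why: Dess–Martin oxidation of the secondary alcohol returns the C13 ketone and removes the epimer mixture at C13.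

Step 15
Reactants: 20 saturated C13 ketone
Product: 21 enone (C11=C12–C13=O) with C9 methallyl and C4–OTBDPS
Conditions: LiN(iPr)2 (1.1 equiv), THF, −78 °C; then PhS(Cl)=NtBu, −78 °C
Reagents that add atoms: none
Why: Kinetic deprotonation at the less substituted C12 followed by Mukaiyama dehydrogenation (sulfinimidoyl chloride, α-sulfilimine, syn-elimination toward H11) should give the C11=C12 enone and erase the transient C11 center.

Step 16
Reactants: 21 enone with C4–OTBDPS
Product: 22 C4 primary alcohol
Conditions: Bu4NF, AcOH, THF, 23 °C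
Reagents that add atoms: none
Why: Fluoride desilylation buffered with acetic acid frees the primary alcohol without enolising the enone.

Step 17
Reactants: 22 C4 primary alcohol
Product: 23 C4 aldehyde
Conditions: Dess–Martin periodinane, pyridine, CH2Cl2, 23 °C
Reagents that add atoms: none
Why: Dess–Martin oxidation gives the aldehyde, which cannot epimerise because C3 is quaternary.

Step 18
Reactants: 23 C4 aldehyde; 24 tributyl(prop-2-en-1-yl)stannane
Product: 25 (4R)-homoallylic alcohol (diene for ring closure)
Conditions: MgBr2·OEt2 (3 equiv), CH2Cl2, −78 °C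
Reagents that add atoms: none
Why: In this chelation-controlled allylstannane addition (Keck-type allylation) magnesium should bridge the aldehyde oxygen and the ring oxygen on C3, so that the allyl group enters from the side of the C3 methyl, anti to C2, and gives the 4R carbinol while the enone ketone is left alone.

Step 19
Reactants: 25 (4R)-homoallylic alcohol
Product: 26 (4R,6Z)-oxonene alcohol (tetracyclic core with free C4–OH)
Conditions: second-generation Grubbs catalyst (H2IMes)(PCy3)Cl2Ru=CHPh (10 mol%), PhMe (0.002 M), 80 °C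
Reagents that add atoms: none
Why: Ring-closing olefin metathesis joins C6 and C7 to the nine-membered oxonene, whose ring size enforces the Z trisubstituted olefin; the closure is a known type for 2,9-cis-bridged eunicellane cores, and no stereocenter is formed.

Step 20
Reactants: 26 (4R,6Z)-oxonene alcohol; 27 butanoic anhydride
Product: 28 CNP0271677.1, (1R,2S,3S,4R,6Z,9S,10S,14R,15R)-13-oxo-2,9:3,16-diepoxyeunicella-6,11-dien-4-yl butanoate
Conditions: DMAP, Et3N, CH2Cl2, 23 °C
Reagents that add atoms: none
Why: DMAP-catalysed esterification of the hindered C4 alcohol with the anhydride gives the butanoate without touching any stereocenter.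

**Compound list**

1 | prop-2-yn-1-ol | C#CCO | starting material
2 | tert-butyldiphenyl(prop-2-yn-1-yloxy)silane | C#CCO[Si](c1ccccc1)(c1ccccc1)C(C)(C)C | intermediate
3 | ethyl 4-[(tert-butyldiphenylsilyl)oxy]but-2-ynoate | CCOC(=O)C#CCO[Si](c1ccccc1)(c1ccccc1)C(C)(C)C | intermediate
4 | ethyl (2Z)-4-[(tert-butyldiphenylsilyl)oxy]-3-methylbut-2-enoate | CCOC(=O)/C=C(/C)CO[Si](c1ccccc1)(c1ccccc1)C(C)(C)C | intermediate
5 | (2Z)-4-[(tert-butyldiphenylsilyl)oxy]-3-methylbut-2-en-1-ol | OC/C=C(/C)CO[Si](c1ccccc1)(c1ccccc1)C(C)(C)C | intermediate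
6 | [(2S,3R)-3-{[(tert-butyldiphenylsilyl)oxy]methyl}-3-methyloxiran-2-yl]methanol | OC[C@@H]1O[C@]1(C)CO[Si](c2ccccc2)(c2ccccc2)C(C)(C)C | intermediate
7 | 1-(triphenyl-λ5-phosphanylidene)propan-2-one | CC(=O)C=P(c1ccccc1)(c1ccccc1)c1ccccc1 | starting material
8 | (2R,3R)-3-{[(tert-butyldiphenylsilyl)oxy]methyl}-3-methyloxirane-2-carbaldehyde (epoxy aldehyde, not isolated) | O=C[C@@H]1O[C@]1(C)CO[Si](c2ccccc2)(c2ccccc2)C(C)(C)C | intermediate
9 | (3E)-4-[(2S,3R)-3-{[(tert-butyldiphenylsilyl)oxy]methyl}-3-methyloxiran-2-yl]but-3-en-2-one | CC(=O)/C=C/[C@@H]1O[C@]1(C)CO[Si](c2ccccc2)(c2ccccc2)C(C)(C)C | intermediate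
10 | (3E,5S,6S)-7-[(tert-butyldiphenylsilyl)oxy]-5-hydroxy-6-methyl-6-(prop-2-yn-1-yloxy)hept-3-en-2-one | CC(=O)/C=C/[C@H](O)[C@@](C)(OCC#C)CO[Si](c1ccccc1)(c1ccccc1)C(C)(C)C | intermediate
11 | (2E)-but-2-enoic anhydride (crotonic anhydride) | C/C=C/C(=O)OC(=O)/C=C/C | starting material
12 | (3E,5S,6S)-7-[(tert-butyldiphenylsilyl)oxy]-6-methyl-2-oxo-6-(prop-2-yn-1-yloxy)hept-3-en-5-yl (2E)-but-2-enoate | CC(=O)/C=C/[C@H](OC(=O)/C=C/C)[C@@](C)(OCC#C)CO[Si](c1ccccc1)(c1ccccc1)C(C)(C)C | intermediate
13 | (3E,5S,6S)-2-[(tert-butyldimethylsilyl)oxy]-7-[(tert-butyldiphenylsilyl)oxy]-6-methyl-6-(prop-2-yn-1-yloxy)hepta-1,3-dien-5-yl (2E)-but-2-enoate | C=C(O[Si](C)(C)C(C)(C)C)/C=C/[C@H](OC(=O)/C=C/C)[C@@](C)(OCC#C)CO[Si](c1ccccc1)(c1ccccc1)C(C)(C)C | intermediate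
14 | Diels–Alder adduct (not isolated): cis-fused γ-lactone (C9=O, ring O on C2) on a cyclohexene with the C13 OTBS enol ether (C13=C14) and the C11 methyl trans to C9; H1 cis to H10 and trans to H2; C2 carries the C3(Me)(O-propargyl)(CH2OTBDPS) carbon | O=C1O[C@H]([C@@](C)(OCC#C)CO[Si](c3ccccc3)(c3ccccc3)C(C)(C)C)[C@H]2C=C(O[Si](C)(C)C(C)(C)C)C[C@H](C)[C@@H]12 | intermediate
15 | tricyclic keto lactone: γ-lactone (C9=O) cis-fused to a cyclohexanone (C13=O, 11-methyl) that is cis-fused at C1–C14 to the oxepane (C14–C15–C16–O–C3–C2–C1) with C15 exocyclic methylene; C3 bears methyl and CH2OTBDPS; H1, H10 and H14 all cis, H2 trans to H1 | O=C1O[C@H]2[C@@H]3[C@H]1[C@@H](C)CC(=O)[C@@H]3C(=C)CO[C@@]2(C)CO[Si](c4ccccc4)(c4ccccc4)C(C)(C)C | intermediate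
16 | lactol diol: as 15 with C9 hemiacetal (anomer mixture) and C13 carbinol (epimer mixture) | OC1O[C@H]2[C@@H]3[C@H]1[C@@H](C)CC(O)[C@@H]3C(=C)CO[C@@]2(C)CO[Si](c4ccccc4)(c4ccccc4)C(C)(C)C | intermediate
17 | (15R)-methyl lactol diol: as 16 with the C15 methyl (trans to C13 on the oxepane) in place of the methylene | OC1O[C@H]2[C@@H]3[C@H]1[C@@H](C)CC(O)[C@@H]3[C@@H](C)CO[C@@]2(C)CO[Si](c4ccccc4)(c4ccccc4)C(C)(C)C | intermediate
18 | trimethyl(2-methylprop-2-en-1-yl)silane | C=C(C)C[Si](C)(C)C | starting material
19 | (9S)-9-(2-methylprop-2-en-1-yl) tetrahydrofuran (2,9-cis) with C13 carbinol (epimer mixture), oxepane and C4–OTBDPS | C=C(C)C[C@@H]1O[C@H]2[C@@H]3[C@H]1[C@@H](C)CC(O)[C@@H]3[C@@H](C)CO[C@@]2(C)CO[Si](c4ccccc4)(c4ccccc4)C(C)(C)C | intermediate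
20 | saturated C13 ketone: as 19 with C13=O | C=C(C)C[C@@H]1O[C@H]2[C@@H]3[C@H]1[C@@H](C)CC(=O)[C@@H]3[C@@H](C)CO[C@@]2(C)CO[Si](c4ccccc4)(c4ccccc4)C(C)(C)C | intermediate
21 | enone: C11(Me)=C12–C13=O, C9 methallyl, oxepane, C4–OTBDPS | C=C(C)C[C@@H]1O[C@H]2[C@@H]3[C@H]1C(C)=CC(=O)[C@@H]3[C@@H](C)CO[C@@]2(C)CO[Si](c4ccccc4)(c4ccccc4)C(C)(C)C | intermediate
22 | C4 primary alcohol: as 21 with CH2OH on C3 | C=C(C)C[C@@H]1O[C@H]2[C@@H]3[C@H]1C(C)=CC(=O)[C@@H]3[C@@H](C)CO[C@@]2(C)CO | intermediate
23 | C4 aldehyde: as 21 with CHO on C3 | C=C(C)C[C@@H]1O[C@H]2[C@@H]3[C@H]1C(C)=CC(=O)[C@@H]3[C@@H](C)CO[C@@]2(C)C=O | intermediate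
24 | tributyl(prop-2-en-1-yl)stannane | C=CC[Sn](CCCC)(CCCC)CCCC | starting material
25 | (4R)-homoallylic alcohol: C3 bears CH(OH)CH2CH=CH2, C9 bears methallyl | C=C(C)C[C@@H]1O[C@H]2[C@@H]3[C@H]1C(C)=CC(=O)[C@@H]3[C@@H](C)CO[C@@]2(C)[C@H](O)CC=C | intermediate
26 | (4R,6Z)-oxonene alcohol: the target skeleton with free C4–OH | O[C@@H]1C/C=C(/C)C[C@@H]2O[C@H]3[C@@H]4[C@H]2C(C)=CC(=O)[C@@H]4[C@@H](C)CO[C@@]13C | intermediate
27 | butanoic anhydride | CCCC(=O)OC(=O)CCC | starting material
28 | CNP0271677.1, (1R,2S,3S,4R,6Z,9S,10S,14R,15R)-13-oxo-2,9:3,16-diepoxyeunicella-6,11-dien-4-yl butanoate | CCCC(=O)O[C@@H]1C/C=C(/C)C[C@@H]2O[C@H]3[C@@H]4[C@H]2C(C)=CC(=O)[C@@H]4[C@@H](C)CO[C@@]13C | target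

**Step count and risks**

Total step count: 20. Longest linear sequence: 20 steps (from 1).

Steps most likely to fail:

1. Step 10 (key step). What may go wrong: after the cycloaddition the enol silane may be lost by protodesilylation, or the alkyne may be attacked in the 8-endo sense or hydrated, before 7-exo C–C bond formation; the ester-tethered cycloaddition itself may also be slow enough for dimerisation to compete. Fallback (sets out from 9, comes back at 15): the C14–C15 bond would be made by palladium-catalysed coupling of the same cycloaddition-derived enol silane with a vinyl bromide instead of by π-acid activation of an alkyne. Epoxide 9 would be opened with 2-bromoprop-2-en-1-ol (BF3·OEt2, as in step 7) to the 2-bromoallyl ether hydroxy enone F1, which would be acylated with 11 to the crotonate ester F2 and silylated (TBSOTf, Et3N) to the silyloxydiene F3. Heating F3 in toluene should give the Diels–Alder adduct F4, now isolated. Treatment of F4 with Pd2(dba)3/P(tBu)3, Bu3SnF and CsF in toluene at 85 °C (intramolecular α-alkenylation of the tin enolate formed from the enol silane, a known cross-coupling of enol silanes with vinyl halides) should close the oxepane and give 15.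

2. Step 12. What may go wrong: poor facial selectivity if the iridium is not held by the C13 oxygen (hydrogen then enters from the face away from the cyclohexane ring and gives the C15 epimer), or migration of the exocyclic olefin into the ring by the iridium hydride. Fallback (sets out from 16, comes back at 17; no new compound, F0): directed syn-hydrogenation would be replaced by stepwise hydrogen-atom-transfer reduction (Mn(dpm)3, PhSiH3, tBuOOH, iPrOH, 23 °C). The tertiary C15 radical formed by Markovnikov hydrogen-atom transfer is quenched under product-stability control, which should favour the methyl trans to C13 (pseudo-equatorial on the oxepane).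

3. Step 18. What may go wrong: poor facial selectivity if chelation through the tetrahydrofuran oxygen on C2 or an open, non-chelated transition state competes with chelation through the oxepane oxygen on C3, which would give the C4 epimer. Fallback (sets out from 23, comes back at 25; no new compound, F0): substrate control would be replaced by reagent control in a Brown allylboration, using the enantiomer of B-allyldiisopinocampheylborane that adds to the Re face of aldehydes (the reagent from (−)-α-pinene), Et2O, −78 °C, ethanolamine work-up. The closed six-membered transition state of the allylborane overrides the chelate preference, and the ketone is not attacked at this temperature.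

**Further compounds**

F1 | step 10 | (3E,5S,6S)-6-[(2-bromoprop-2-en-1-yl)oxy]-7-[(tert-butyldiphenylsilyl)oxy]-5-hydroxy-6-methylhept-3-en-2-one | CC(=O)/C=C/[C@H](O)[C@@](C)(OCC(Br)=C)CO[Si](c1ccccc1)(c1ccccc1)C(C)(C)C
F2 | step 10 | (3E,5S,6S)-6-[(2-bromoprop-2-en-1-yl)oxy]-7-[(tert-butyldiphenylsilyl)oxy]-6-methyl-2-oxohept-3-en-5-yl (2E)-but-2-enoate | CC(=O)/C=C/[C@H](OC(=O)/C=C/C)[C@@](C)(OCC(Br)=C)CO[Si](c1ccccc1)(c1ccccc1)C(C)(C)C
F3 | step 10 | (3E,5S,6S)-6-[(2-bromoprop-2-en-1-yl)oxy]-2-[(tert-butyldimethylsilyl)oxy]-7-[(tert-butyldiphenylsilyl)oxy]-6-methylhepta-1,3-dien-5-yl (2E)-but-2-enoate | C=C(O[Si](C)(C)C(C)(C)C)/C=C/[C@H](OC(=O)/C=C/C)[C@@](C)(OCC(Br)=C)CO[Si](c1ccccc1)(c1ccccc1)C(C)(C)C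
F4 | step 10 | Diels–Alder adduct with 2-bromoallyl ether on the C3 oxygen (otherwise as 14) | O=C1O[C@H]([C@@](C)(OCC(Br)=C)CO[Si](c3ccccc3)(c3ccccc3)C(C)(C)C)[C@H]2C=C(O[Si](C)(C)C(C)(C)C)C[C@H](C)[C@@H]12
F0 | step 12 | none | none
F0 | step 18 | none | none
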